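# Proposed synthesis of CNP0081547.1, a (2S)-flavanone–flavone biaryl

Labels for the target. Flavanone half: ring A (C4a, C5, C6, C7, C8, C8a), ring C (O1, C2, C3, C4), ring B (4-methoxyphenyl on C2). Flavone half: ring D (dihydroxybenzo ring), ring E (pyranone), ring F (anisole ring; C1′ on ring E, C3′ bonded to C6 of ring A, C4′ bearing OMe). C2 is S (O1 > aryl > C3 > H), as in the given SMILES.

## The problem

The target is a 3′,6-linked biflavonoid: a (2S)-5,7-dihydroxy-4′-methoxyflavanone (rings A, C, B) bonded through C6 of ring A to C3′ of ring F of a 5,7-dihydroxy-4′-methoxyflavone (rings D, E, F). The C6–C3′ bond is a biaryl bond with three ortho oxygen substituents (5-OH, 7-OH, 4′-OMe) at the most crowded carbon of a phloroglucinol ring, a poor site for cross-coupling. C6 and C8 of ring A differ only in which neighbouring oxygen is tied into ring C, so any route that arylates a finished ring A, or closes ring C with the aryl group in place, has to tell them apart, and ring opening to the chalcone can interchange them. The only stereocentre, C2, is a benzylic ether carbon β to the C4 ketone. It is lost by retro-oxa-Michael opening under base (more slowly under acid), and with no second stereocentre to relay from it has to be set by a catalyst, late, and then kept away from base. Four phenols must end free beside two aryl methyl ethers, so the protecting groups have to leave under neutral conditions. The feature that opens a way round the biaryl coupling is that ring A (C4a, C5, C6, C7, C8, C8a) is a phloroglucinol, the aromatic tautomer of a cyclohexane-1,3,5-trione, with the aryl-bearing carbon C6 between the oxygen-bearing carbons C5 and C7. Read this way, C6–C7 with ring F is an arylacetyl unit, and O1, C2, C3, C4, C4a, C8a, C8 and C5 are the atoms of a 2-methyl-4-pyranone-3-carboxylate. Ring A can therefore be grown between an arylacetic acid and a preformed ring C, with the biaryl bond arising by aromatisation and the 6/8 question answered by connectivity.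

## Retrosynthesis

**18 ⇒ 17 (four O–CH2Ph bonds).** The last step should touch protecting groups only. Benzyl is preferred to methyl (indistinguishable from the two OMe that stay), to acetal groups (acid removal endangers the 4-methoxybenzylic C2–O1 bond) and to acyl groups (basic removal opens ring C). Tetrabenzyl ether 17 contains the whole skeleton and the stereocentre. The forward reaction is a hydrogenolysis that must spare C2–O1 and the ring E double bond.

**17 ⇒ 15 + 16 (the C2–ring B bond).** Cutting C2–aryl instead of O1–C2 avoids the chalcone, and with it both the 6/8 ambiguity and the reversible oxa-Michael closure. The precursor, chromone 15, has no stereocentre, and (4-methoxyphenyl)boronic acid 16 is commercial. The forward reaction is a catalyst-controlled, base-free conjugate arylation of the chromone C2=C3 bond. It must choose one face and must leave ring E, whose β-carbon already carries an aryl group, alone.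

**15 ⇒ 14 (O5–benzyl and O7–benzyl).** Diol 14 is benzylated so that the chelated 5-OH and the acidic 7-OH do not interfere with the palladium step, and so that all four phenols carry the same group for one final deprotection. The forward reaction is a double Williamson etherification at two hindered phenols.

**14 ⇒ 8 + 11 (C7–C8 and C4a–C5 of ring A; key disconnection).** Cutting the biaryl bond C6–C3′ would leave a tri-ortho-substituted coupling and a C6-selective halogenation; cutting ring A does not. It leads to arylacetic acid 8 (one flavone with a CH2CO2H arm) and methyl 2-methyl-4-oxo-4H-pyran-3-carboxylate 11. The latter is an eight-carbon achiral pyranone whose methyl group becomes C8, whose ester carbon becomes C5 and whose ring is ring C. Forward, 8 is activated as acyl imidazole 12, the lithiated methyl group of 11 is acylated to keto ester 13, and 13 closes onto its own ester and aromatises. The step makes two C–C bonds, ring A, both ring A phenols and the hindered biaryl. The aryl group can only end at C6.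

**8 ⇒ 7 ⇒ 5 + 6 (C3′–CH2).** The arylacetic arm comes from ester 7, made by palladium-catalysed coupling of bromoflavone 5 with Reformatsky reagent 6. This sp2–sp3 coupling at a bromide with one ortho substituent replaces the far harder biaryl coupling. Hydrolysis gives 8.

**5 ⇒ 4 ⇒ 2 + 3; 2 ⇒ 1 (ring E).** The flavone is built first, by chalcone condensation of acetophenone 2 with 3-bromo-4-methoxybenzaldehyde 3 to give 4, then oxidative cyclisation. At this stage strong base and hot iodine/DMSO harm nothing. Acetophenone 2 comes from commercial 2′,4′,6′-trihydroxyacetophenone 1 by selective dibenzylation.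

**11 ⇒ 10 ⇒ 9 (C3–CO2Me of the pyranone).** Maltol 9 is a 2-methyl-4-pyranone with oxygen on the carbon that must carry the ester. Its triflate 10 is methoxycarbonylated to 11. Both steps are standard, and 11 is reached in two steps from a commodity chemical.

## Roads not taken

**Alternative 1:** cut the biaryl bond C6–C3′ between two finished halves (the obvious route). The forward key step is a Suzuki–Miyaura coupling of (2S)-6-iodoflavanone A1 with flavone boronic acid A2 to give 17.
- The halide carbon is flanked by two alkoxy groups and the boronic acid by one, so oxidative addition and transmetalation are slow and protodeboronation competes.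
- A1 needs C6-selective iodination (5-OH free, 7-O protected) followed by protection of the hindered 5-OH, all on a compound that already carries the labile stereocentre.
- The hot basic coupling medium promotes retro-oxa-Michael opening of ring C and loss of enantiopurity.
- The chosen plan never makes this bond by coupling and creates C2 after all basic steps.

**Alternative 2:** cut O1–C2 (ring C last, classical flavonoid logic). The precursor is 2′,4′,6′-trihydroxychalcone A3 carrying the ring F substituent; the forward key step is an enantioselective intramolecular oxa-Michael addition to flavanone A4.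
- A3 has two non-equivalent ortho hydroxyls. Closure through one gives A4, through the other the 8-aryl isomer A5, with no intrinsic bias and interconversion through the chalcone.
- Asymmetric oxa-Michael closure of unactivated polyhydroxychalcones is reversible and poorly controlled.
- A3 still requires the hindered aryl–phloroglucinol bond to be made.
- The chosen plan fixes O1 in ring C before ring A exists and sets C2 by an irreversible C–C bond formation.

**Alternative 3:** the same ring A annulation, but on an enantiopure ring C. The forward key step is Claisen–Dieckmann annulation of 12 with methyl (2S)-2-(4-methoxyphenyl)-6-methyl-4-oxo-3,4-dihydro-2H-pyran-5-carboxylate A6, giving A4 directly and saving steps 9 and 10.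
- A6 has an sp3 CH2 next to the ketone. Its deprotonation leads to E1cB loss of O1, ring opening and racemisation.
- The dienolate of a dihydropyranone lacks the bias that directs 4-pyranone carbanions to the exocyclic carbon.
- The flavanone would be formed in the presence of excess amide and methoxide.
- A6 has no short enantioselective synthesis.
- In the chosen plan 11 has no stereocentre and no sp3 C–H other than the methyl group, and C2 is made afterwards under base-free conditions.

Key step: step 8

Remark on the chemistry: rotation about the C6–C3′ axis (three ortho oxygen substituents, one ortho hydrogen) is assumed fast at room temperature, so no axial stereochemistry is controlled; the target SMILES specifies none.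

## Route

Step 1
Reactants: 1 1-(2,4,6-trihydroxyphenyl)ethan-1-one
Product: 2 1-[2,4-bis(benzyloxy)-6-hydroxyphenyl]ethan-1-one
Conditions: BnBr (2.05 equiv), K2CO3, acetone, reflux
Reagents that add atoms: benzyl bromide, BrCc1ccccc1
Why: Williamson etherification; one ortho hydroxyl is hydrogen-bonded to the acetyl carbonyl and is the least nucleophilic, so with two equivalents of bromide the other two oxygens should be alkylated.

Step 2
Reactants: 2 1-[2,4-bis(benzyloxy)-6-hydroxyphenyl]ethan-1-one; 3 3-bromo-4-methoxybenzaldehyde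
Product: 4 (E)-1-[2,4-bis(benzyloxy)-6-hydroxyphenyl]-3-(3-bromo-4-methoxyphenyl)prop-2-en-1-one
Conditions: KOH (50% aq.), EtOH, 23 °C; then 1 M HCl
Reagents that add atoms: none
Why: Claisen–Schmidt condensation of a methyl ketone with a non-enolisable aldehyde; dehydration gives the conjugated E-enone, and aryl bromide and benzyl ethers are inert to hydroxide at room temperature.

Step 3
Reactants: 4 (E)-1-[2,4-bis(benzyloxy)-6-hydroxyphenyl]-3-(3-bromo-4-methoxyphenyl)prop-2-en-1-one
Product: 5 5,7-bis(benzyloxy)-2-(3-bromo-4-methoxyphenyl)-4H-chromen-4-one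
Conditions: I2 (10 mol %), DMSO, 130 °C
Reagents that add atoms: none
Why: Iodine-catalysed oxidative cyclisation of a 2′-hydroxychalcone (oxa-Michael closure, α-iodination, loss of HI), with DMSO as terminal oxidant; this standard flavone synthesis should tolerate benzyl ethers and the aryl bromide.

Step 4
Reactants: 5 5,7-bis(benzyloxy)-2-(3-bromo-4-methoxyphenyl)-4H-chromen-4-one; 6 (2-ethoxy-2-oxoethyl)zinc bromide
Product: 7 ethyl 2-{5-[5,7-bis(benzyloxy)-4-oxo-4H-chromen-2-yl]-2-methoxyphenyl}acetate
Conditions: Pd2(dba)3 (2.5 mol %), XPhos (6 mol %), THF, 65 °C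
Reagents that add atoms: none
Why: Negishi-type coupling of a Reformatsky reagent with an aryl bromide (palladium-catalysed α-arylation of a zinc ester enolate); the zinc enolate is mild enough not to add to the vinylogous-ester carbonyl of the flavone, and the bulky biarylphosphine handles the ortho-methoxy bromide.

Step 5
Reactants: 7 ethyl 2-{5-[5,7-bis(benzyloxy)-4-oxo-4H-chromen-2-yl]-2-methoxyphenyl}acetate
Product: 8 2-{5-[5,7-bis(benzyloxy)-4-oxo-4H-chromen-2-yl]-2-methoxyphenyl}acetic acid
Conditions: LiOH·H2O, THF–MeOH–H2O, 23 °C; then 1 M HCl to pH 3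
Reagents that add atoms: lithium hydroxide, [Li+].[OH-]
Why: Saponification of an unhindered ethyl ester; at room temperature hydroxide should not open the 2-aryl-substituted pyranone ring of the flavone.

Step 6
Reactants: 9 3-hydroxy-2-methyl-4H-pyran-4-one (maltol)
Product: 10 2-methyl-4-oxo-4H-pyran-3-yl trifluoromethanesulfonate
Conditions: Tf2O, pyridine, CH2Cl2, 0 °C
Reagents that add atoms: trifluoromethanesulfonic anhydride, O=S(=O)(OS(=O)(=O)C(F)(F)F)C(F)(F)F
Why: O-sulfonylation of the enolic hydroxyl of maltol, the only nucleophilic site, gives an enol triflate suited to palladium chemistry.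

Step 7
Reactants: 10 2-methyl-4-oxo-4H-pyran-3-yl trifluoromethanesulfonate
Product: 11 methyl 2-methyl-4-oxo-4H-pyran-3-carboxylate
Conditions: Pd(OAc)2 (5 mol %), dppp (6 mol %), CO (1 atm), Et3N, MeOH–DMF, 60 °C
Reagents that add atoms: carbon monoxide, [C-]#[O+]; methanol, CO
Why: Palladium-catalysed alkoxycarbonylation of an enol triflate (oxidative addition, CO insertion, methanolysis of the acylpalladium species); the electron-poor triflate should add readily to zerovalent palladium.

Step 8
Reactants: 8 2-{5-[5,7-bis(benzyloxy)-4-oxo-4H-chromen-2-yl]-2-methoxyphenyl}acetic acid; 11 methyl 2-methyl-4-oxo-4H-pyran-3-carboxylate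
Product: 14 6-{5-[5,7-bis(benzyloxy)-4-oxo-4H-chromen-2-yl]-2-methoxyphenyl}-5,7-dihydroxy-4H-chromen-4-one, via acyl imidazole 12 (not isolated), via keto ester 13 (not isolated)
Conditions: 8, CDI (1.1 equiv), THF, 23 °C, Ar purge; added to 11 (1.2 equiv) and LiN(SiMe3)2 (3.5 equiv), THF, −78 → 23 °C, then 50 °C; 1 M HCl
Reagents that add atoms: none
Why: Proposed new method: LiN(SiMe3)2 removes a proton from the 2-methyl group of 11, the only sp3 C–H in the molecule, to give a dienolate stabilised by ring ketone and ester, and this carbanion is acylated at its exocyclic carbon by acyl imidazole 12 (Claisen stage, bond C7–C8), giving keto ester 13 as its enolate. Proton exchange through the imidazole and lithium imidazolide set free makes the less stable enolate at the benzylic carbon C6 available, and this attacks the neighbouring ring ester in a 6-(enolendo)-exo-trig Dieckmann closure (bond C5–C4a); loss of methoxide and enolisation of the resulting 2-aryl-1,3-dione aromatise ring A as its 5,7-diphenoxide, the thermodynamic sink of the sequence. The closest known reaction type is the toluate-anion annulation of o-toluates with acyl donors (Claisen acylation at the benzylic carbon, then Dieckmann closure onto the ortho ester to give naphthalene-1,3-diols), together with the known lithiation and exocyclic acylation of 2-methyl-4-pyranones and 2-methylchromones; new is the use of a 4-pyranone-3-carboxylate in the role of the toluate. One ring (ring A) is closed, two C–C bonds are formed and no stereocentre is created. The selectivities needed are C- over O-acylation in the first stage and C- over O-cyclisation (enol lactone) in the second: both O-acyl products are active esters that imidazolide or methoxide reopen, whereas the aromatic diphenoxide cannot revert. Position selectivity (6-aryl, not 8-aryl) needs no control, because C6 is bonded to both new oxygen-bearing carbons and O1 is already part of ring C in 11. Conjugate attack on the unsubstituted O–CH= carbon of the pyranone is held back by complete deprotonation of 11 before 12 is added.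

Step 9
Reactants: 14 6-{5-[5,7-bis(benzyloxy)-4-oxo-4H-chromen-2-yl]-2-methoxyphenyl}-5,7-dihydroxy-4H-chromen-4-one
Product: 15 5,7-bis(benzyloxy)-6-{5-[5,7-bis(benzyloxy)-4-oxo-4H-chromen-2-yl]-2-methoxyphenyl}-4H-chromen-4-one
Conditions: BnBr (3 equiv), K2CO3, Bu4NI (cat.), DMF, 60 °C
Reagents that add atoms: benzyl bromide, BrCc1ccccc1
Why: Williamson etherification; the acidic 7-OH reacts first and the chelated, hindered 5-OH follows in warm DMF with iodide catalysis, while dry carbonate should not open the chromone.

Step 10
Reactants: 15 5,7-bis(benzyloxy)-6-{5-[5,7-bis(benzyloxy)-4-oxo-4H-chromen-2-yl]-2-methoxyphenyl}-4H-chromen-4-one; 16 (4-methoxyphenyl)boronic acid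
Product: 17 (2S)-5,7-bis(benzyloxy)-6-{5-[5,7-bis(benzyloxy)-4-oxo-4H-chromen-2-yl]-2-methoxyphenyl}-2-(4-methoxyphenyl)-2,3-dihydro-4H-chromen-4-one
Conditions: Pd(OCOCF3)2 (10 mol %), (R)-t-BuPyOx (12 mol %), NH4PF6 (30 mol %), H2O (5 equiv), ClCH2CH2Cl, 60 °C
Reagents that add atoms: none
Why: Palladium-catalysed asymmetric conjugate addition of an arylboronic acid to a chromone (transmetalation, enantio-determining insertion of C2=C3 into the aryl–palladium bond, protonolysis of the palladium enolate by water), which creates C2 irreversibly without base, so the retro-oxa-Michael path is closed. The pyridine-oxazoline ligand sets the face; by the face model of the parent cyclic-enone additions the (R)-ligand, (R)-4-tert-butyl-2-(pyridin-2-yl)-4,5-dihydrooxazole, is expected to give 2S, and the antipode is equally available should the sense be opposite. Ring E is not attacked because insertion at its aryl-substituted β-carbon would build a quaternary centre and is far slower.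

Step 11
Reactants: 17 (2S)-5,7-bis(benzyloxy)-6-{5-[5,7-bis(benzyloxy)-4-oxo-4H-chromen-2-yl]-2-methoxyphenyl}-2-(4-methoxyphenyl)-2,3-dihydro-4H-chromen-4-one
Product: 18 (2S)-6-[5-(5,7-dihydroxy-4-oxo-4H-chromen-2-yl)-2-methoxyphenyl]-5,7-dihydroxy-2-(4-methoxyphenyl)-2,3-dihydro-4H-chromen-4-one
Conditions: H2 (1 atm), 10% Pd/C, EtOAc–THF, 23 °C, stopped at full debenzylation
Reagents that add atoms: none
Why: Hydrogenolysis of aryl benzyl ethers under neutral conditions, routine for benzylated flavones and flavanones; C2 is not touched, and the methyl ethers, the conjugated ring E double bond and the C2–O1 bond react much more slowly than O-benzyl groups at one atmosphere.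

## Compound list

1 | 1-(2,4,6-trihydroxyphenyl)ethan-1-one | CC(=O)c1c(O)cc(O)cc1O | starting material
2 | 1-[2,4-bis(benzyloxy)-6-hydroxyphenyl]ethan-1-one | CC(=O)c1c(O)cc(OCc2ccccc2)cc1OCc1ccccc1 | intermediate
3 | 3-bromo-4-methoxybenzaldehyde | COc1ccc(C=O)cc1Br | starting material
4 | (E)-1-[2,4-bis(benzyloxy)-6-hydroxyphenyl]-3-(3-bromo-4-methoxyphenyl)prop-2-en-1-one | COc1ccc(/C=C/C(=O)c2c(O)cc(OCc3ccccc3)cc2OCc2ccccc2)cc1Br | intermediate
5 | 5,7-bis(benzyloxy)-2-(3-bromo-4-methoxyphenyl)-4H-chromen-4-one | COc1ccc(-c2cc(=O)c3c(OCc4ccccc4)cc(OCc4ccccc4)cc3o2)cc1Br | intermediate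
6 | (2-ethoxy-2-oxoethyl)zinc bromide (commercial THF solution) | CCOC(=O)C[Zn]Br | starting material
7 | ethyl 2-{5-[5,7-bis(benzyloxy)-4-oxo-4H-chromen-2-yl]-2-methoxyphenyl}acetate | CCOC(=O)Cc1cc(-c2cc(=O)c3c(OCc4ccccc4)cc(OCc4ccccc4)cc3o2)ccc1OC | intermediate
8 | 2-{5-[5,7-bis(benzyloxy)-4-oxo-4H-chromen-2-yl]-2-methoxyphenyl}acetic acid | OC(=O)Cc1cc(-c2cc(=O)c3c(OCc4ccccc4)cc(OCc4ccccc4)cc3o2)ccc1OC | intermediate
9 | 3-hydroxy-2-methyl-4H-pyran-4-one (maltol) | Cc1occc(=O)c1O | starting material
10 | 2-methyl-4-oxo-4H-pyran-3-yl trifluoromethanesulfonate | Cc1occc(=O)c1OS(=O)(=O)C(F)(F)F | intermediate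
11 | methyl 2-methyl-4-oxo-4H-pyran-3-carboxylate | COC(=O)c1c(C)occc1=O | intermediate
12 | 2-{5-[5,7-bis(benzyloxy)-4-oxo-4H-chromen-2-yl]-2-methoxyphenyl}-1-(1H-imidazol-1-yl)ethan-1-one | COc1ccc(-c2cc(=O)c3c(OCc4ccccc4)cc(OCc4ccccc4)cc3o2)cc1CC(=O)n1ccnc1 | intermediate (not isolated)
13 | methyl 2-(3-{5-[5,7-bis(benzyloxy)-4-oxo-4H-chromen-2-yl]-2-methoxyphenyl}-2-oxopropyl)-4-oxo-4H-pyran-3-carboxylate | COC(=O)c1c(CC(=O)Cc2cc(-c3cc(=O)c4c(OCc5ccccc5)cc(OCc5ccccc5)cc4o3)ccc2OC)occc1=O | intermediate (not isolated)
14 | 6-{5-[5,7-bis(benzyloxy)-4-oxo-4H-chromen-2-yl]-2-methoxyphenyl}-5,7-dihydroxy-4H-chromen-4-one | COc1ccc(-c2cc(=O)c3c(OCc4ccccc4)cc(OCc4ccccc4)cc3o2)cc1-c1c(O)cc2occc(=O)c2c1O | intermediate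
15 | 5,7-bis(benzyloxy)-6-{5-[5,7-bis(benzyloxy)-4-oxo-4H-chromen-2-yl]-2-methoxyphenyl}-4H-chromen-4-one | COc1ccc(-c2cc(=O)c3c(OCc4ccccc4)cc(OCc4ccccc4)cc3o2)cc1-c1c(OCc2ccccc2)cc2occc(=O)c2c1OCc1ccccc1 | intermediate
16 | (4-methoxyphenyl)boronic acid | COc1ccc(B(O)O)cc1 | starting material
17 | (2S)-5,7-bis(benzyloxy)-6-{5-[5,7-bis(benzyloxy)-4-oxo-4H-chromen-2-yl]-2-methoxyphenyl}-2-(4-methoxyphenyl)-2,3-dihydro-4H-chromen-4-one | COc1ccc([C@@H]2CC(=O)c3c(cc(OCc4ccccc4)c(-c4cc(-c5cc(=O)c6c(OCc7ccccc7)cc(OCc7ccccc7)cc6o5)ccc4OC)c3OCc3ccccc3)O2)cc1 | intermediate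
18 | (2S)-6-[5-(5,7-dihydroxy-4-oxo-4H-chromen-2-yl)-2-methoxyphenyl]-5,7-dihydroxy-2-(4-methoxyphenyl)-2,3-dihydro-4H-chromen-4-one | COc1ccc([C@@H]2CC(=O)c3c(cc(O)c(-c4cc(-c5cc(=O)c6c(O)cc(O)cc6o5)ccc4OC)c3O)O2)cc1 | target

## Step count and least certain steps

Total step count: 11. Longest linear sequence: 9 steps (1, 2, 3, 4, 5, 8, 9, 10, 11); steps 6 and 7 form the short second branch.

**Step 8 (key step, proposed new method).**
- Most likely failure: acyl transfer to oxygen instead of carbon, or closure to the enol lactone with the sequence stalling before ring A forms.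
- Also possible: conjugate addition of carbanions to the unsubstituted ring carbon of 11 with ring opening, and α-deprotonation of the acyl imidazole to a ketene that oligomerises. The doubly stabilised anion of 11 is a weak nucleophile, which favours these side paths.
- Fallback (known chemistry, from 5, returning at 15):
  - Miyaura borylation of 5 (B2pin2, Pd(dppf)Cl2, KOAc, dioxane, 90 °C) gives 5,7-bis(benzyloxy)-2-[4-methoxy-3-(4,4,5,5-tetramethyl-1,3,2-dioxaborolan-2-yl)phenyl]-4H-chromen-4-one F1.
  - Purchased 5,7-dihydroxy-4H-chromen-4-one F2 is benzylated at the non-chelated oxygen (BnBr, K2CO3, acetone) to 7-(benzyloxy)-5-hydroxy-4H-chromen-4-one F3.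
  - F3 is iodinated ortho to the chelated hydroxyl (benzyltrimethylammonium dichloroiodate, CaCO3, CH2Cl2–MeOH), as 5-hydroxy-7-alkoxyflavones are, to 7-(benzyloxy)-5-hydroxy-6-iodo-4H-chromen-4-one F4.
  - F4 is benzylated at O5 (BnBr, K2CO3, DMF) to 5,7-bis(benzyloxy)-6-iodo-4H-chromen-4-one F5.
  - Suzuki–Miyaura coupling of F1 with F5 (Pd(OAc)2, SPhos, anhydrous K3PO4, toluene, 100 °C) gives 15.
  - The hindered coupling is then run on an achiral chromone, before C2 exists, so base cannot cost enantiopurity.

**Step 10.**
- Most likely failure: low conversion or poor facial selectivity. The 5,7-dialkoxy pattern makes the chromone a weak acceptor, the peri benzyloxy group crowds the carbonyl through which the substrate binds, and the electron-rich boronic acid is prone to protodeboronation and homocoupling.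
- Fallback (from 15, returning at 17):
  - Racemic arylation of 15 with 16 using Pd(OCOCF3)2 and 2,2′-bipyridine gives racemic 5,7-bis(benzyloxy)-6-{5-[5,7-bis(benzyloxy)-4-oxo-4H-chromen-2-yl]-2-methoxyphenyl}-2-(4-methoxyphenyl)-2,3-dihydro-4H-chromen-4-one F6.
  - Kinetic resolution by asymmetric transfer hydrogenation follows (RuCl(p-cymene)(TsDPEN), HCO2H–Et3N), using the catalyst enantiomer that reduces the 2R ketone faster.
  - This leaves (2S)-ketone 17 and converts the other enantiomer into (2R,4R)-5,7-bis(benzyloxy)-6-{5-[5,7-bis(benzyloxy)-4-oxo-4H-chromen-2-yl]-2-methoxyphenyl}-2-(4-methoxyphenyl)-3,4-dihydro-2H-chromen-4-ol F7, removed by chromatography.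

**Step 4.**
- Most likely failure: slow coupling at the ortho-methoxy bromide with hydrodebromination taking over, or addition of the zinc enolate to the flavone.
- Fallback (from 5, returning at 8, which also removes step 5):
  - Suzuki–Miyaura allylation of 5 with allylboronic acid pinacol ester (Pd(dppf)Cl2, K2CO3, dioxane–H2O, 80 °C) gives 2-(3-allyl-4-methoxyphenyl)-5,7-bis(benzyloxy)-4H-chromen-4-one F8.
  - Lemieux–Johnson cleavage (K2OsO4·2H2O cat., NaIO4, 2,6-lutidine, dioxane–H2O) gives 2-{5-[5,7-bis(benzyloxy)-4-oxo-4H-chromen-2-yl]-2-methoxyphenyl}acetaldehyde F9.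
  - Pinnick oxidation (NaClO2, NaH2PO4, 2-methylbut-2-ene, t-BuOH–H2O) gives 8.

**Step 11.**
- Most likely failure: over-reduction, either hydrogenolytic opening of the benzylic C2–O1 bond (activated by the 4-methoxyphenyl group) or saturation of the ring E double bond, while the two benzyl ethers flanking the biaryl bond cleave slowly.
- Fallback (from 17 directly to 18): non-reductive Lewis-acid debenzylation with BCl3 and pentamethylbenzene as cation scavenger in CH2Cl2 at −78 °C. This removes aryl benzyl ethers, leaves non-chelated aryl methyl ethers, and involves no hydrogen. It passes through no new compound, F0.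

## Further compounds

F1 | step 8 | 5,7-bis(benzyloxy)-2-[4-methoxy-3-(4,4,5,5-tetramethyl-1,3,2-dioxaborolan-2-yl)phenyl]-4H-chromen-4-one | COc1ccc(-c2cc(=O)c3c(OCc4ccccc4)cc(OCc4ccccc4)cc3o2)cc1B1OC(C)(C)C(C)(C)O1
F2 | step 8 | 5,7-dihydroxy-4H-chromen-4-one (purchased) | O=c1ccoc2cc(O)cc(O)c12
F3 | step 8 | 7-(benzyloxy)-5-hydroxy-4H-chromen-4-one | O=c1ccoc2cc(OCc3ccccc3)cc(O)c12
F4 | step 8 | 7-(benzyloxy)-5-hydroxy-6-iodo-4H-chromen-4-one | O=c1ccoc2cc(OCc3ccccc3)c(I)c(O)c12
F5 | step 8 | 5,7-bis(benzyloxy)-6-iodo-4H-chromen-4-one | O=c1ccoc2cc(OCc3ccccc3)c(I)c(OCc3ccccc3)c12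
F6 | step 10 | racemic 5,7-bis(benzyloxy)-6-{5-[5,7-bis(benzyloxy)-4-oxo-4H-chromen-2-yl]-2-methoxyphenyl}-2-(4-methoxyphenyl)-2,3-dihydro-4H-chromen-4-one | COc1ccc(C2CC(=O)c3c(cc(OCc4ccccc4)c(-c4cc(-c5cc(=O)c6c(OCc7ccccc7)cc(OCc7ccccc7)cc6o5)ccc4OC)c3OCc3ccccc3)O2)cc1
F7 | step 10 | (2R,4R)-5,7-bis(benzyloxy)-6-{5-[5,7-bis(benzyloxy)-4-oxo-4H-chromen-2-yl]-2-methoxyphenyl}-2-(4-methoxyphenyl)-3,4-dihydro-2H-chromen-4-ol | COc1ccc([C@H]2C[C@@H](O)c3c(cc(OCc4ccccc4)c(-c4cc(-c5cc(=O)c6c(OCc7ccccc7)cc(OCc7ccccc7)cc6o5)ccc4OC)c3OCc3ccccc3)O2)cc1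
F8 | step 4 | 2-(3-allyl-4-methoxyphenyl)-5,7-bis(benzyloxy)-4H-chromen-4-one | C=CCc1cc(-c2cc(=O)c3c(OCc4ccccc4)cc(OCc4ccccc4)cc3o2)ccc1OC
F9 | step 4 | 2-{5-[5,7-bis(benzyloxy)-4-oxo-4H-chromen-2-yl]-2-methoxyphenyl}acetaldehyde | O=CCc1cc(-c2cc(=O)c3c(OCc4ccccc4)cc(OCc4ccccc4)cc3o2)ccc1OC
F0 | step 11 | none | none
A1 | alternative 1 | (2S)-5,7-bis(benzyloxy)-6-iodo-2-(4-methoxyphenyl)-2,3-dihydro-4H-chromen-4-one | COc1ccc([C@@H]2CC(=O)c3c(cc(OCc4ccccc4)c(I)c3OCc3ccccc3)O2)cc1
A2 | alternative 1 | {5-[5,7-bis(benzyloxy)-4-oxo-4H-chromen-2-yl]-2-methoxyphenyl}boronic acid | COc1ccc(-c2cc(=O)c3c(OCc4ccccc4)cc(OCc4ccccc4)cc3o2)cc1B(O)O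
A3 | alternative 2 | (E)-1-(3-{5-[5,7-bis(benzyloxy)-4-oxo-4H-chromen-2-yl]-2-methoxyphenyl}-2,4,6-trihydroxyphenyl)-3-(4-methoxyphenyl)prop-2-en-1-one | COc1ccc(/C=C/C(=O)c2c(O)cc(O)c(-c3cc(-c4cc(=O)c5c(OCc6ccccc6)cc(OCc6ccccc6)cc5o4)ccc3OC)c2O)cc1
A4 | alternative 2 | (2S)-6-{5-[5,7-bis(benzyloxy)-4-oxo-4H-chromen-2-yl]-2-methoxyphenyl}-5,7-dihydroxy-2-(4-methoxyphenyl)-2,3-dihydro-4H-chromen-4-one | COc1ccc([C@@H]2CC(=O)c3c(cc(O)c(-c4cc(-c5cc(=O)c6c(OCc7ccccc7)cc(OCc7ccccc7)cc6o5)ccc4OC)c3O)O2)cc1
A5 | alternative 2 | 8-{5-[5,7-bis(benzyloxy)-4-oxo-4H-chromen-2-yl]-2-methoxyphenyl}-5,7-dihydroxy-2-(4-methoxyphenyl)-2,3-dihydro-4H-chromen-4-one | COc1ccc(C2CC(=O)c3c(O)cc(O)c(-c4cc(-c5cc(=O)c6c(OCc7ccccc7)cc(OCc7ccccc7)cc6o5)ccc4OC)c3O2)cc1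
A6 | alternative 3 | methyl (2S)-2-(4-methoxyphenyl)-6-methyl-4-oxo-3,4-dihydro-2H-pyran-5-carboxylate | COc1ccc([C@@H]2CC(=O)C(C(=O)OC)=C(C)O2)cc1
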